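**Remark on the chemistry (assumptions):** The target has no stereocentre. In the twofold steps only the stage at which both arms have reacted is numbered; half-converted species, acylium ions and peracid adducts carry no number. Mapping indanone C7a → coumarin C8a, C5 → C6 and C4 → C5 through 8, 9 and 11 shows the regiochemistry to be self-consistent, so no structure needed correction. The way to 8 is shortened by merging condensation and reduction into one operation (step 2).

## Structural features

The target 11 (C18H10O8) is built from two 2H-chromen-2-one (coumarin) bicycles, four rings in all, joined by one diaryl ether oxygen between C6 of unit A and C5' of unit B. Unit A has a free hydroxyl at C7, next to the ether. Unit B has a catechol at C6'/C7', so its benzene ring is pentasubstituted and the ether carbon C5' is flanked on both sides (C4a' and C6'). There are no stereocentres, and the only double bonds outside the arenes are the two ring-locked C3=C4 enoates, so nothing stereochemical has to be set or kept. The fragile parts are the two aryl lactones, which hydroxide or alkoxide opens (most easily at the 3,4-dihydro stage), and the phenol/catechol array, which is oxidised to quinones by air in base or by DDQ. The real difficulty is regiochemical: a diaryl ether with three ortho substituents must be made, and a ring oxygen and a three-carbon acyl arm must then be placed on neighbouring carbons (C8a/C4a and C8a'/C4a') of two differently oxygenated rings without ever telling one phenol from another. The key step uses the fact that each ring oxygen O1 (O1') lies between the acyl carbon C2 (C2') and an aryl carbon C8a (C8a') whose para position C6 (C6') carries oxygen. A C2–C8a carbon–carbon bond can therefore stand in for O1, be made by Friedel–Crafts acylation, and later be turned into C2–O1–C8a by migration of the electron-rich aryl carbon.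

## Logic of the disconnections

**11 ⇒ 10.** The three O–H groups at C7, C6' and C7' are replaced by O–CH3. The free phenols would not survive peracid, DDQ or hot strong acid, whereas methyl ethers pass through all of them. Nothing is gained in skeleton, but the oxidation-sensitive functions are removed from every earlier stage. The demand on the forward step is cleavage of three aryl methyl ethers without harm to the diaryl ether or the lactones.

**10 ⇒ 9.** The C3=C4 and C3'=C4' double bonds are saturated. The lactones come from saturated five-membered ketones and so are formed in the dihydro state. The gain is that 9 is open to ring expansion. The demand is a late twofold dehydrogenation that acts at the benzylic C4 and C4' positions only.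

**9 ⇒ 8.** The O1–C8a and O1'–C8a' bonds are cut and C2–C8a and C2'–C8a' are joined instead, which contracts each lactone to a cyclopentanone. Two aryl ester bonds, which would otherwise need two regiodefined phenols, become carbon–carbon bonds that a ring closure can set. Both heterocycles then arise in a single operation. The demand is that in both ketones the aryl carbon migrates and not the methylene, and that the oxidant spares the oxygen-rich rings.

**8 ⇒ 7.** The two aryl–carbonyl bonds (C1–C7a of each indanone) are cut. Two rings disappear and a diaryl ether with two identical propanoic acid arms remains. The demand is regiochemical. The arm on the ring with three oxygens has only one free ortho position. The arm on the other ring must close para to the aryloxy oxygen and not at the position wedged between arm and ether.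

**7 ⇒ 3 + 4.** Each arm is cut between its benzylic carbon and the carbon next to the carboxyl group (the future C4–C3 and C4'–C3' bonds). The benzylic carbons become the aldehyde carbons of 3, and the two-carbon acid units come from two molecules of 4. Both arms are thus installed together from one symmetrical type of reaction. The demand is that condensation, reduction and decarboxylation all go to completion on both arms.

**3 ⇒ 1 + 2.** The ether bond between the oxygen of 1 and C2 of 2 (the future O–C5' bond) is cut. The halogen of 2 is ortho to a formyl group and so is activated for C–O coupling, and 1 has a single phenol, so only one ether can form. All ring oxygens and the full substitution pattern are bought with the two starting materials. The demand is a coupling at a carbon flanked on both sides, in the presence of two aldehydes.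

## Other disconnections considered

**Alternative 1:** Ring A is cut across C5–C6 and C4a–C8a. In the forward direction the diene A2, a 1-methoxy-1,3-bis(trimethylsilyloxy)butadiene that carries the complete O-methylated coumarin B as its 4-aryloxy group, would add to methyl propiolate A3 in a [4+2] sense. The terminal diene carbon would bond to the β-carbon of the alkyne, and loss of methanol and of the silyl groups would give the resorcylate A1.
- In its favour: ring A would arrive with O1 and the C7 oxygen already free and with a carbon substituent at C4a, and its regiochemistry follows from the polarisation of both partners. The diaryl ether would be made beforehand by SN2 alkylation of the phenol A4 at an sp3 carbon. On that point it is better than the chosen plan, which needs a hindered aryl C–O coupling.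
- Against it here: A4 is an uncommon 5-hydroxycoumarin that needs its own synthesis. Making A2 requires two enol silylations with LiN(iPr)2 and Me3SiCl in the presence of an electrophilic coumarin. A1 is still several operations from a coumarin: the ester must be brought to the aldehyde level beside a lactone that the same hydride would attack, then olefinated and lactonised, before the two ethers of ring B are cleaved.
- Comparison: on structure, both plans deliver the correct oxygen pattern of ring A, and the alternative frees the C7 hydroxyl without deprotection, a small advantage. On mechanism, a cycloaddition–aromatisation is as dependable in principle as the ring expansion of 8, but here it meets functional-group conflicts that the chosen plan does not have. On step economy it is clearly longer than the six steps of the chosen plan, and a final demethylation is needed in both.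

**Alternative 2:** Both pyranone rings are cut at O1–C8a and O1'–C8a', which leaves the bis-(E)-cinnamic acid A5, one condensation away from 3. In the forward direction riboflavin under visible light and O2 would first isomerise each E-alkene to Z by energy transfer. It would then oxidise the substrate by single-electron transfer so that each carboxylate oxygen bonds to the ortho carbon and the ring rearomatises, giving A6, which is the same compound as 10.
- In its favour: it is the shortest route (ether formation, condensation, photocyclisation, demethylation: four steps against six). It has no reduce-then-reoxidise detour, it is catalytic with O2 as the terminal oxidant, and the lactones never exist in the labile dihydro state. On step count and redox economy it is better than the chosen plan.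
- Against it here: four photochemical events must succeed on one molecule. The excited flavin is a strong oxidant that could attack the trioxygenated ring or the products. Coumarins absorb light and can photodimerise. The precedent is for single cinnamic acids at high dilution.
- Comparison: on structure, the two plans are equal in kind, since each must choose between the two free ortho positions of ring A (here in the C–O closure, in the chosen plan in step 3) and each has only one position open on ring B. On mechanism, the ionic Friedel–Crafts closure followed by a polar 1,2-shift is better precedented for electron-rich, polyoxygenated arenes than a twofold radical-cation lactonisation. On step economy the alternative wins by two steps. It is kept as the fallback for the key step.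

**Alternative 3:** Ring B is cut across C8a'–C4a', C5'–C6' and C8a'–C8'. In the forward direction heating the cyclobutenone A7 with the aryl ynol ether A8 (its aryloxy group is the O-methylated coumarin A, its other alkyne substituent a dimethyl acetal) would start a cascade. A7 would open to a vinylketene and undergo regioselective [2+2] addition to A8. A second four-electron ring opening, a six-electron electrocyclisation and tautomerisation would then give the phenol A9.
- In its favour: the most crowded ring would be built with full positional control in one thermal step without reagents. The O1' phenol would sit next to a masked aldehyde at C4a', ready for olefination and lactonisation. No aryl C–O coupling at a hindered carbon is needed, which is better than the chosen plan. On regiocontrol of ring B it is the equal of the chosen plan.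
- Against it here: A7 and A8 each need a multistep preparation. Aryl ynol ethers are usually generated with alkyllithium bases, which the lactone of coumarin A would not tolerate. An aryloxyalkyne is a weaker ketene partner than an alkoxy- or silyloxyalkyne. After A9, acetal hydrolysis, olefination, lactonisation and demethylation still follow.
- Comparison: on structure, both plans are regiochemically secure for ring B. On mechanism, a pericyclic cascade is elegant but depends on two delicate partners, whereas the chosen plan uses robust ionic steps on stable intermediates. On step economy the alternative is markedly longer than six steps.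

Key step: step 4

## Route

**Step 1**
Reactants: 1 isovanillin (3-hydroxy-4-methoxybenzaldehyde); 2 2-bromo-3,4-dimethoxybenzaldehyde
Product: 3 2-(5-formyl-2-methoxyphenoxy)-3,4-dimethoxybenzaldehyde
Conditions: CuI (10 mol %), N,N-dimethylglycine (30 mol %), Cs2CO3 (2 equiv), 1,4-dioxane, 100 °C, Ar
Reagents that add atoms: none
Why: Ullmann-type C–O coupling in which the caesium phenoxide of 1 is arylated by 2, whose ortho-formyl group activates the C–Br bond and can coordinate copper; 1 has a single phenol, so only one ether can form.

**Step 2**
Reactants: 3 2-(5-formyl-2-methoxyphenoxy)-3,4-dimethoxybenzaldehyde; 4 Meldrum's acid (2,2-dimethyl-1,3-dioxane-4,6-dione)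
Product: 7 3-{2-[5-(2-carboxyethyl)-2-methoxyphenoxy]-3,4-dimethoxyphenyl}propanoic acid, via bis(arylidene Meldrum's acid) 5 (not isolated), via bis(benzyl Meldrum's acid) 6 (not isolated)
Conditions: 4 (2.3 equiv), HCO2H/Et3N (5:2), 25 °C, then 95 °C; aq HCl
Reagents that add atoms: none
Why: Known one-pot reductive alkylation of Meldrum's acid in triethylammonium formate: Knoevenagel condensation gives 5, formate delivers hydride to the doubly activated alkene to give 6, and on heating the water released in the condensation opens each dioxanedione, which loses acetone and CO2 to leave the propanoic acid arms.

**Step 3**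
Reactants: 7 3-{2-[5-(2-carboxyethyl)-2-methoxyphenoxy]-3,4-dimethoxyphenyl}propanoic acid
Product: 8 5-[(5,6-dimethoxy-1-oxo-2,3-dihydro-1H-inden-4-yl)oxy]-6-methoxy-2,3-dihydro-1H-inden-1-one
Conditions: P2O5/MeSO3H (1:10 w/w), 0.05 M, 25 to 50 °C; ice water
Reagents that add atoms: none
Why: Twofold intramolecular Friedel–Crafts acylation through the mixed anhydride or acylium ion; the arm on the ring from 2 has one free ortho position (para to its C3 methoxy group), and the arm on the ring from 1 should close para to the aryloxy oxygen and not at the position crowded between arm and ether, with dilution favouring five-membered closure over intermolecular acylation.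

**Step 4**
Reactants: 8 5-[(5,6-dimethoxy-1-oxo-2,3-dihydro-1H-inden-4-yl)oxy]-6-methoxy-2,3-dihydro-1H-inden-1-one
Product: 9 6-[(6,7-dimethoxy-2-oxo-3,4-dihydro-2H-chromen-5-yl)oxy]-7-methoxy-3,4-dihydro-2H-chromen-2-one
Conditions: mCPBA (3.0 equiv), CF3CO2H (2 equiv), CH2Cl2, 0 °C to rt, dark; cold aq Na2S2O3/NaHCO3 wash
Reagents that add atoms: mCPBA (3-chloroperoxybenzoic acid), OOC(=O)c1cccc(Cl)c1
Why: Each acid-activated ketone adds the peracid to give a Criegee adduct, and the aryl carbon C7a, held antiperiplanar to the O–O bond, shifts from carbon to oxygen as 3-chlorobenzoate leaves, so that oxygen is inserted between C2 and C8a (C2' and C8a'). The closest known reaction type is the Baeyer–Villiger oxidation of 1-indanones to 3,4-dihydrocoumarins, the cyclic counterpart of the oxidation of 4-alkoxyaryl ketones to aryl esters. Each six-membered lactone is closed by a 1,2-shift ring expansion of a five-membered ketone and not by a cyclisation, so no ring-closure constraint applies and the two rings expand independently. No stereocentre is formed. The step needs aryl migration in preference to methylene migration, and this is secured by the oxygen para to each migrating carbon (the aryloxy oxygen on C5 of the ring A indanone, the methoxy group on C5 of the ring B indanone), which stabilises the positive charge on the bridging aryl group in the transition state. It also needs the oxidant to spare the arenes, which is why mCPBA with a mild acid is preferred to CF3CO3H and why each product ring, now O-acylated, is less prone to hydroxylation than its precursor. The position of each carbonyl, and therefore of each O1, was already fixed in step 3, and the excess of peracid is there to carry the less electrophilic ring A ketone to completion.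

**Step 5**
Reactants: 9 6-[(6,7-dimethoxy-2-oxo-3,4-dihydro-2H-chromen-5-yl)oxy]-7-methoxy-3,4-dihydro-2H-chromen-2-one
Product: 10 6-[(6,7-dimethoxy-2-oxo-2H-chromen-5-yl)oxy]-7-methoxy-2H-chromen-2-one
Conditions: DDQ (3.0 equiv), 1,4-dioxane (dry), reflux
Reagents that add atoms: none
Why: Known quinone dehydrogenation of 3,4-dihydrocoumarins: DDQ abstracts hydride from the benzylic C4 and C4' positions, each para to a methoxy group (C7, C7'), and loss of the C3 proton gives the conjugated 2-pyranone; the methyl ethers keep the rings from being oxidised to quinones.

**Step 6**
Reactants: 10 6-[(6,7-dimethoxy-2-oxo-2H-chromen-5-yl)oxy]-7-methoxy-2H-chromen-2-one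
Product: 11 6-[(6,7-dihydroxy-2-oxo-2H-chromen-5-yl)oxy]-7-hydroxy-2H-chromen-2-one (target)
Conditions: BBr3 (8 equiv), CH2Cl2, −78 °C to rt; degassed H2O, 0 °C
Reagents that add atoms: none
Why: Standard BBr3 demethylation of methoxycoumarins: each methoxy oxygen binds boron and bromide attacks the methyl group (SN2), then hydrolysis frees the phenols; the diaryl ether has no alkyl carbon to attack and the lactones are only reversibly complexed, while the acidic, oxygen-free work-up protects the catechol.

## Compound list

1 | isovanillin (3-hydroxy-4-methoxybenzaldehyde) | COc1ccc(C=O)cc1O | starting material
2 | 2-bromo-3,4-dimethoxybenzaldehyde | COc1ccc(C=O)c(Br)c1OC | starting material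
3 | 2-(5-formyl-2-methoxyphenoxy)-3,4-dimethoxybenzaldehyde | COc1ccc(C=O)cc1Oc1c(OC)c(OC)ccc1C=O | intermediate
4 | Meldrum's acid (2,2-dimethyl-1,3-dioxane-4,6-dione) | CC1(C)OC(=O)CC(=O)O1 | starting material
5 | bis(arylidene Meldrum's acid): 5-{[3-(6-[(2,2-dimethyl-4,6-dioxo-1,3-dioxan-5-ylidene)methyl]-2,3-dimethoxyphenoxy)-4-methoxyphenyl]methylidene}-2,2-dimethyl-1,3-dioxane-4,6-dione | COc1ccc(C=C2C(=O)OC(C)(C)OC2=O)cc1Oc1c(OC)c(OC)ccc1C=C1C(=O)OC(C)(C)OC1=O | intermediate (not isolated)
6 | bis(benzyl Meldrum's acid): 5-{[3-(6-[(2,2-dimethyl-4,6-dioxo-1,3-dioxan-5-yl)methyl]-2,3-dimethoxyphenoxy)-4-methoxyphenyl]methyl}-2,2-dimethyl-1,3-dioxane-4,6-dione | COc1ccc(CC2C(=O)OC(C)(C)OC2=O)cc1Oc1c(OC)c(OC)ccc1CC1C(=O)OC(C)(C)OC1=O | intermediate (not isolated)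
7 | 3-{2-[5-(2-carboxyethyl)-2-methoxyphenoxy]-3,4-dimethoxyphenyl}propanoic acid | COc1ccc(CCC(=O)O)cc1Oc1c(OC)c(OC)ccc1CCC(=O)O | intermediate
8 | 5-[(5,6-dimethoxy-1-oxo-2,3-dihydro-1H-inden-4-yl)oxy]-6-methoxy-2,3-dihydro-1H-inden-1-one | COc1cc2c(cc1Oc1c(OC)c(OC)cc3c1CCC3=O)CCC2=O | intermediate
9 | 6-[(6,7-dimethoxy-2-oxo-3,4-dihydro-2H-chromen-5-yl)oxy]-7-methoxy-3,4-dihydro-2H-chromen-2-one | COc1cc2OC(=O)CCc2cc1Oc1c(OC)c(OC)cc2OC(=O)CCc12 | intermediate
10 | 6-[(6,7-dimethoxy-2-oxo-2H-chromen-5-yl)oxy]-7-methoxy-2H-chromen-2-one | COc1cc2oc(=O)ccc2cc1Oc1c(OC)c(OC)cc2oc(=O)ccc12 | intermediate
11 | 6-[(6,7-dihydroxy-2-oxo-2H-chromen-5-yl)oxy]-7-hydroxy-2H-chromen-2-one | O=c1ccc2cc(Oc3c(O)c(O)cc4oc(=O)ccc34)c(O)cc2o1 | target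

## Step count and risks

Total step count: 6. Longest linear sequence: 6 steps (from 1 or 2 to 11; 4 enters in step 2).

**Step 4 (key step).** The most likely failure is incomplete or misdirected oxygen insertion. The ring A ketone is conjugated to the para aryloxy oxygen and should add peracid slowly. Forcing it invites electrophilic hydroxylation of the oxygen-rich rings, acid-promoted opening of the lactone formed first, or some methylene migration. Fallback: bypass the ketone stage. Setting out from 3, Knoevenagel–Doebner condensation with malonic acid F1 (pyridine, cat. piperidine, 100 °C) should give the bis-(E)-cinnamic acid F2 (the same compound as A5). Riboflavin (5 mol %), O2 and violet-blue light in MeCN/MeOH at rt should then close both pyranone rings by E→Z isomerisation and oxidative C–O bond formation. The fallback rejoins the route at 10, so steps 2 to 5 are not needed; its own weak point is the choice of closure site on ring A.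

**Step 1.** The most likely failure is slow C–O bond formation at the doubly flanked C–Br carbon, which leaves time for reductive loss of bromine from 2 and base-induced degradation of the aldehydes. Fallback: a metal-free nucleophilic aromatic substitution. Setting out from 1, the phenoxide (K2CO3, DMF, 110 °C) should displace fluoride from 2-fluoro-3,4-dimethoxybenzaldehyde F3 through a Meisenheimer adduct stabilised by the ortho-formyl group. It rejoins the route at 3.

**Step 5.** The most likely failure is stalling after one ring has been dehydrogenated, because hydride abstraction beside a lactone carbonyl is slow, with loss of material by lactone opening during long heating. Fallback: α-selenation and selenoxide elimination. Setting out from 9, LiN(SiMe3)2 (2.2 equiv) in THF at −78 °C followed by PhSeCl should give the bis(3-phenylselanyl) lactone F4 (mixture of diastereomers). H2O2 in CH2Cl2 at 0 °C should then oxidise selenium and trigger syn-elimination toward C4 and C4'. It rejoins the route at 10.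

**Step 3.** The most likely failure is intermolecular acylation and oligomer formation competing with the slower closure onto ring A, which is activated only by the para aryloxy oxygen, together with C-sulfonylation or ether cleavage in the hot acid. Fallback: catalytic Lewis-acid acylation from the Meldrum's acid stage. Setting out from 6, isolated by stopping step 2 at 25 °C, Sc(OTf)3 (10 mol %) in MeNO2 at 100 °C should acylate each ring with loss of acetone and CO2. It rejoins the route at 8 and makes no new compound.

## Further compounds

F1 | step 4 | malonic acid | OC(=O)CC(=O)O
F2 | step 4 | (2E)-3-{2-[5-((E)-2-carboxyethenyl)-2-methoxyphenoxy]-3,4-dimethoxyphenyl}prop-2-enoic acid | COc1ccc(/C=C/C(=O)O)cc1Oc1c(OC)c(OC)ccc1/C=C/C(=O)O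
F3 | step 1 | 2-fluoro-3,4-dimethoxybenzaldehyde | COc1ccc(C=O)c(F)c1OC
F4 | step 5 | 6-{[6,7-dimethoxy-2-oxo-3-(phenylselanyl)-3,4-dihydro-2H-chromen-5-yl]oxy}-7-methoxy-3-(phenylselanyl)-3,4-dihydro-2H-chromen-2-one (mixture of diastereomers) | COc1cc2OC(=O)C([Se]c3ccccc3)Cc2cc1Oc1c(OC)c(OC)cc2OC(=O)C([Se]c3ccccc3)Cc12
F0 | step 3 | none | none
A1 | alternative 1 | methyl 5-[(6,7-dimethoxy-2-oxo-2H-chromen-5-yl)oxy]-2,4-dihydroxybenzoate | COC(=O)c1cc(Oc2c(OC)c(OC)cc3oc(=O)ccc23)c(O)cc1O
A2 | alternative 1 | 5-{[4-methoxy-2,4-bis(trimethylsilyloxy)buta-1,3-dien-1-yl]oxy}-6,7-dimethoxy-2H-chromen-2-one (double-bond geometry not defined) | COC(O[Si](C)(C)C)=CC(O[Si](C)(C)C)=COc1c(OC)c(OC)cc2oc(=O)ccc12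
A3 | alternative 1 | methyl propiolate | C#CC(=O)OC
A4 | alternative 1 | 5-hydroxy-6,7-dimethoxy-2H-chromen-2-one | COc1cc2oc(=O)ccc2c(O)c1OC
A5 | alternative 2 | (2E)-3-{2-[5-((E)-2-carboxyethenyl)-2-methoxyphenoxy]-3,4-dimethoxyphenyl}prop-2-enoic acid | COc1ccc(/C=C/C(=O)O)cc1Oc1c(OC)c(OC)ccc1/C=C/C(=O)O
A6 | alternative 2 | 6-[(6,7-dimethoxy-2-oxo-2H-chromen-5-yl)oxy]-7-methoxy-2H-chromen-2-one | COc1cc2oc(=O)ccc2cc1Oc1c(OC)c(OC)cc2oc(=O)ccc12
A7 | alternative 3 | 2,3-dimethoxycyclobut-2-en-1-one | COC1=C(OC)C(=O)C1
A8 | alternative 3 | 6-[(3,3-dimethoxyprop-1-yn-1-yl)oxy]-7-methoxy-2H-chromen-2-one | COC(OC)C#COc1cc2ccc(=O)oc2cc1OC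
A9 | alternative 3 | 6-[2-(dimethoxymethyl)-3-hydroxy-5,6-dimethoxyphenoxy]-7-methoxy-2H-chromen-2-one | COC(OC)c1c(O)cc(OC)c(OC)c1Oc1cc2ccc(=O)oc2cc1OC
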